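The earlier runs and the new flask stem from a simulated flask with made-up constants, noise included.

Take the amounts first: charges stand in mM, readings in percent of the charge.

| flask | solid substrate | remark | time |
|---|---|---|---|
| alpha | 10 mM | run made earlier |  |
| gamma | 40 mM | run made earlier |  |
| flask | 20 mM |  | 8.0 h |

| run | time / h | target / % | starting material / % | solid substrate / % |
|---|---|---|---|---|
| alpha | 0.333 | 0.3 | 1.2 | 93.1 |
| alpha | 1.00 | 0.2 | 2.3 | 77.8 |
| alpha | 1.50 | 1.1 | 1.4 | 66.9 |
| alpha | 2.50 | 2.8 | 0.9 | 45.6 |
| alpha | 4.00 | 7.0 | 2.8 | 13.7 |
| alpha | 5.00 | 11.5 | 0 | 0 |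
| gamma | 0.417 | 0 | 0.6 | 98.1 |
| gamma | 0.667 | 0 | 1.3 | 96.6 |
| gamma | 1.00 | 0 | 0.5 | 93.7 |
| gamma | 2.00 | 0 | 1.0 | 89.6 |
| gamma | 3.00 | 1.5 | 0.1 | 84.2 |
| gamma | 5.00 | 2.6 | 0.7 | 73.5 |

(standard deviation of a reading: 0.5 percentage points)

- as a solid, counted per litre of solution: solid substrate
- at the start none of the solid substrate is in solution
- starting material means what is dissolved; the solid is not counted in it
- starting material is what solid substrate becomes in solution

- target at 8.0 h, in percent of the solid substrate charged
- concentration of starting material in solution at 8.0 h, in percent of saturation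

Read the solid substrate from the first reading of each run: the alpha run loses 2.17 mM h⁻¹ up to 4.00 h and the gamma run 2.15 mM h⁻¹ up to 5.00 h, about the same, though the charges differ. Call their mean the feed F, 2.16 mM h⁻¹, the solid substrate lost per hour.

Now climb the ladder of times. On the fastest rung, dissolved starting material averages 0.172 mM in the alpha run, so its residence time is τ = 0.0798 h, a quasi-steady state. On the next rung, the flask's charge lasts T = 9.28 h, much longer than τ and longer than the 8.0 h asked. Expect 13.8% of the solid substrate at that time, and starting material still near 0.860% of the charge. No reading gives the saturation level, so leave that answer open.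

On the slowest rung, the alpha run at 4.00 h has 76.5% of its charge in none of the three measured species, so an unseen pool stands before the target. Assume target grows with the square of time under steady F: the alpha reading gives a clock of 24.6 h, longer than T, and the flask about 14.0% target.

The forecast says 14% target and 100% of saturation, holding that “the solution is still saturated”. The flask gives 13.1% target and 1.40% of saturation.

    solid substrate ⇌ starting material, rate k1*(cs1 - [starting material]) while solid is left; crystals form when [starting material] > cs1 (solubility = 12.0 mM, k = 0.00302 min⁻¹)
    starting material → intermediate A (k = 0.213 min⁻¹)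
    intermediate A ⇌ intermediate B (K = 0.737, k = 0.00230 min⁻¹)
    intermediate A ⇌ target (K = 6.39, k = 9.55 × 10⁻⁴ min⁻¹)

Set F against this flask: the reckoned 13.8% of solid substrate meets 14.2% in the flask at 8.00 h, and starting material stands at 0.838%. Apply F to the neighbouring flask charged with 12 mM: its solid substrate should last 5.57 h, less than the 8.0 h of the reading. That flask shows 0% solid substrate and 0% starting material at 8.00 h, with target at 19.4% of its charge.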